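## Retrosynthetic overview

1. Target ⇐ bis-carbamate of the cis-octalin: both formamides are unveiled last, and the ring A alkene comes from a C2 ketone by enol triflate formation and reduction.
2. Ring B (the key ring, closed last) ⇐ intramolecular Michael addition of the ring A ketone α-carbon (C3) to a nitroalkene (C4); the nitro group is then removed.
3. Nitroalkene ⇐ nitroaldol condensation that unites fragment A (oxolane aldehyde) with fragment B (nitro ketone).
4. Fragment A ⇐ (S)-linalool (epoxidation and 5-exo cyclisation build the oxolane; hydroazidation brings in the C15 nitrogen). Fragment B ⇐ (S)-carvone (ring A and C8; a bridged lactone sets quaternary C7; Curtius rearrangement brings in the C7 nitrogen).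
5. Ring order: the oxolane (in fragment A) and ring A (from carvone) exist before the union; ring B forms in step 16.

Assumption: (S)-(+)-linalool (coriandrol) is taken as a cheap commercial single enantiomer.

Atom labels used in the Why lines: ring A = C1(Me), C2, C3, C8, C9, C10; ring B = C3, C4, C5, C6, C7(Me, N), C8; oxolane = O, C11(Me), C12, C13, C14; C15 = CMe2N.

## Fragment A (steps 1–7)

Step 1
Reactants: 1 (S)-(+)-linalool
Product: 2 (3S)-5-[(2S)-3,3-dimethyloxiran-2-yl]-3-methylpent-1-en-3-ol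
Conditions: ent-Shi ketone (L-fructose-derived, 0.3 equiv), KHSO5 (Oxone), K2CO3, Bu4NHSO4, MeCN/CH2(OMe)2/aq. buffer pH 10.5, 0 °C
Reagents that add atoms: potassium peroxymonosulfate, [K+].[O-]S(=O)(=O)OO
Why: Shi asymmetric epoxidation, in which the chiral dioxirane attacks only the electron-rich trisubstituted alkene and the chosen ketone enantiomer fixes the new epoxide carbon as (S), while the carbinol centre is untouched.

Step 2
Reactants: 2 (3S)-5-[(2S)-3,3-dimethyloxiran-2-yl]-3-methylpent-1-en-3-ol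
Product: 3 2-[(2R,5S)-5-ethenyl-5-methyloxolan-2-yl]propan-2-ol
Conditions: camphor-10-sulfonic acid (0.1 equiv), CH2Cl2, 0 °C
Reagents that add atoms: none
Why: Acid-catalysed 5-exo epoxide opening by the tertiary hydroxyl (epoxy-alcohol cyclisation) inverts the epoxide CH carbon and so gives the cis-2,5-oxolane (C14 R, C11 S); the minor 6-endo pyranoid isomer is removed by chromatography.

Step 3
Reactants: 3 2-[(2R,5S)-5-ethenyl-5-methyloxolan-2-yl]propan-2-ol
Product: 5 (2S,5R)-2-ethenyl-2-methyl-5-(prop-1-en-2-yl)oxolane, via chlorosulfite 4 (not isolated)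
Conditions: SOCl2, pyridine, CH2Cl2, −20 to 0 °C
Reagents that add atoms: none
Why: Dehydration through the chlorosulfite (E2 with pyridine) takes a methyl proton, because the only other β-hydrogen sits on the hindered ring carbon next to oxygen, so no stereocentre is touched.

Step 4
Reactants: 5 (2S,5R)-2-ethenyl-2-methyl-5-(prop-1-en-2-yl)oxolane
Product: 6 (2S,5R)-5-(2-azidopropan-2-yl)-2-ethenyl-2-methyloxolane
Conditions: Co(BF4)2·6H2O (6 mol%), Schiff-base ligand from 3,5-di-tert-butylsalicylaldehyde and potassium 2-amino-2,2-diphenylacetate (6 mol%), TsN3, PhSiH3, t-BuOOH (0.3 equiv), EtOH, rt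
Reagents that add atoms: 4-methylbenzenesulfonyl azide, Cc1ccc(cc1)S(=O)(=O)N=[N+]=[N-]
Why: Cobalt-catalysed hydrogen-atom-transfer hydroazidation (Mukaiyama type) puts H on the CH2 terminus and azide on the tertiary radical, and the 1,1-disubstituted alkene reacts ahead of the vinyl group on the quaternary carbon; the new carbon is not stereogenic.

Step 5
Reactants: 6 (2S,5R)-5-(2-azidopropan-2-yl)-2-ethenyl-2-methyloxolane
Product: 8 2-[(2R,5S)-5-ethenyl-5-methyloxolan-2-yl]propan-2-amine, via iminophosphorane 7 (not isolated)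
Conditions: PMe3, THF, rt; then H2O, 50 °C
Reagents that add atoms: none
Why: Staudinger reduction takes the azide to the iminophosphorane with loss of N2, and water hydrolyses it to the tertiary-alkyl amine without touching the alkene.

Step 6
Reactants: 8 2-[(2R,5S)-5-ethenyl-5-methyloxolan-2-yl]propan-2-amine
Product: 9 tert-butyl N-{2-[(2R,5S)-5-ethenyl-5-methyloxolan-2-yl]propan-2-yl}carbamate
Conditions: Boc2O, Et3N, THF, 50 °C
Reagents that add atoms: di-tert-butyl dicarbonate, CC(C)(C)OC(=O)OC(=O)OC(C)(C)C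
Why: Carbamate formation (Boc protection) masks the hindered amine for the later base, radical and palladium steps.

Step 7
Reactants: 9 tert-butyl N-{2-[(2R,5S)-5-ethenyl-5-methyloxolan-2-yl]propan-2-yl}carbamate
Product: 11 tert-butyl N-{2-[(2R,5S)-5-formyl-5-methyloxolan-2-yl]propan-2-yl}carbamate, via ozonide 10 (not isolated)
Conditions: O3, CH2Cl2, −78 °C; then Me2S, −78 °C to rt
Reagents that add atoms: ozone, [O-][O+]=O
Why: Ozonolysis with reductive work-up cuts the only remaining alkene to the aldehyde, which cannot epimerise because its α-carbon (C11) is quaternary.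

## Fragment B (steps 8–14)

Step 8
Reactants: 12 (S)-(+)-carvone
Product: 14 (1S,2S,5S)-2-methyl-5-(prop-1-en-2-yl)cyclohexan-1-ol, via dihydrocarvone 13 (not isolated)
Conditions: Li, NH3(l), THF, EtOH, −78 to −33 °C; NH4Cl
Reagents that add atoms: none
Why: Dissolving-metal (Birch-type) reduction takes the enone through the enolate and the ketone to the thermodynamic all-equatorial alcohol, so C1–Me and C2–OH come out trans to each other and C2–OH cis to the isopropenyl group, which is not reduced.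

Step 9
Reactants: 14 (1S,2S,5S)-2-methyl-5-(prop-1-en-2-yl)cyclohexan-1-ol
Product: 16 (1S,2S,5S)-5-(1-hydroxypropan-2-yl)-2-methylcyclohexan-1-ol, via borane adduct 15 (not isolated)
Conditions: 9-BBN-H (2.3 equiv), THF, 0 °C to rt; then NaOH, H2O2, 0 °C to rt
Reagents that add atoms: hydrogen peroxide, OO
Why: Hydroboration–oxidation adds boron anti-Markovnikov to the 1,1-disubstituted alkene; the new C7 centre forms as a mixture, which does not matter because it is enolised in step 11.

Step 10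
Reactants: 16 (1S,2S,5S)-5-(1-hydroxypropan-2-yl)-2-methylcyclohexan-1-ol
Product: 18 (1S,5S,8S)-4,8-dimethyl-2-oxabicyclo[3.3.1]nonan-3-one, via lactol 17 (not isolated)
Conditions: TEMPO (0.1 equiv), PhI(OAc)2 (2.5 equiv), CH2Cl2, rt
Reagents that add atoms: none
Why: TEMPO-mediated oxidative lactonisation oxidises the primary alcohol selectively, the aldehyde is trapped by the cis-1,3 secondary hydroxyl as a bridged lactol, and this is oxidised to the δ-lactone.

Step 11
Reactants: 18 (1S,5S,8S)-4,8-dimethyl-2-oxabicyclo[3.3.1]nonan-3-one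
Product: 20 (1S,4R,5S,8S)-4,8-dimethyl-4-(2-nitroethyl)-2-oxabicyclo[3.3.1]nonan-3-one, via lithium enolate 19 (not isolated)
Conditions: LiN(i-Pr)2, THF, −78 °C; nitroethylene, −78 °C; AcOH
Reagents that add atoms: nitroethylene, C=C[N+](=O)[O-]
Why: Michael addition of the lactone enolate to nitroethylene can only occur on the exo face, away from the three-carbon bridge of the bicycle, which sets quaternary C7 with the methyl group and the new arm placed as the target needs.

Step 12
Reactants: 20 (1S,4R,5S,8S)-4,8-dimethyl-4-(2-nitroethyl)-2-oxabicyclo[3.3.1]nonan-3-one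
Product: 21 (2R)-2-[(1S,3S,4S)-3-hydroxy-4-methylcyclohexyl]-2-methyl-4-nitrobutanoic acid
Conditions: LiOH, THF/H2O, rt; 1 M HCl to pH 4, 0 °C
Reagents that add atoms: lithium hydroxide, [Li+].[OH-]
Why: Saponification of the strained bridged lactone frees the C2 hydroxyl and the acid, and mild acidification returns the nitro group from its nitronate without Nef cleavage.

Step 13
Reactants: 21 (2R)-2-[(1S,3S,4S)-3-hydroxy-4-methylcyclohexyl]-2-methyl-4-nitrobutanoic acid
Product: 22 (2R)-2-methyl-2-[(1S,4S)-4-methyl-3-oxocyclohexyl]-4-nitrobutanoic acid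
Conditions: Dess–Martin periodinane, CH2Cl2, rt
Reagents that add atoms: none
Why: Dess–Martin oxidation converts the secondary alcohol into the ring ketone and leaves the acid, the nitro group and the equatorial methyl centre next to the new carbonyl alone.

Step 14
Reactants: 22 (2R)-2-methyl-2-[(1S,4S)-4-methyl-3-oxocyclohexyl]-4-nitrobutanoic acid
Product: 26 tert-butyl N-{(2R)-2-[(1S,4S)-4-methyl-3-oxocyclohexyl]-4-nitrobutan-2-yl}carbamate, via mixed anhydride 23 (not isolated), via acyl azide 24 (not isolated), via isocyanate 25 (not isolated)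
Conditions: NaN3, Boc2O, Bu4NBr (0.15 equiv), Zn(OTf)2 (0.03 equiv), THF, 45 °C
Reagents that add atoms: sodium azide, [Na+].[N-]=[N+]=[N-]; di-tert-butyl dicarbonate, CC(C)(C)OC(=O)OC(=O)OC(C)(C)C
Why: One-pot Curtius rearrangement (acyl azide, migration with retention at C7, trapping of the isocyanate by tert-butanol) turns the acid into the Boc-protected α-tertiary amine without amine base, which the primary nitro group tolerates.

## Union and endgame (steps 15–20)

Step 15
Reactants: 11 tert-butyl N-{2-[(2R,5S)-5-formyl-5-methyloxolan-2-yl]propan-2-yl}carbamate; 26 tert-butyl N-{(2R)-2-[(1S,4S)-4-methyl-3-oxocyclohexyl]-4-nitrobutan-2-yl}carbamate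
Product: 29 tert-butyl N-[(2R,4E)-5-[(2S,5R)-5-{2-[(tert-butoxycarbonyl)amino]propan-2-yl}-2-methyloxolan-2-yl]-2-[(1S,4S)-4-methyl-3-oxocyclohexyl]-4-nitropent-4-en-2-yl]carbamate, via nitro alcohol 27 (not isolated), via mesylate 28 (not isolated)
Conditions: DBU (0.1 equiv), THF, 0 °C to rt; then MsCl, Et3N, 0 °C
Reagents that add atoms: none
Why: Henry (nitroaldol) addition of the primary nitroalkane to the non-enolisable aldehyde, followed by E2 elimination of the mesylate, gives the conjugated (E)-nitroalkene, the more stable isomer with the oxolane trans to the nitro group.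

Step 16
Reactants: 29 the (E)-nitroalkene from step 15
Product: 31 cis-fused nitro decalone (ring B closed between C3 and C4; C5 nitro epimers; other centres as in 32), via pyrrolidine enamine 30 (not isolated)
Conditions: pyrrolidine (0.3 equiv), PhCO2H (0.3 equiv), CHCl3, rt
Reagents that add atoms: none
Why: Intramolecular Michael addition under enamine catalysis, in which the less substituted enamine carbon C3 adds to C4 of the nitroalkene through the transition state that keeps the bulky oxolane syn to H8 and away from C9 of ring A (this sets C4), and C3, now α to the ketone, equilibrates to the cis ring fusion that leaves the oxolane equatorial.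

Step 17
Reactants: 31 cis-fused nitro decalone
Product: 32 tert-butyl N-[(1R,4R,4aR,6S,8aS)-4-[(2S,5R)-5-{2-[(tert-butoxycarbonyl)amino]propan-2-yl}-2-methyloxolan-2-yl]-1,6-dimethyl-5-oxodecahydronaphthalen-1-yl]carbamate
Conditions: Bu3SnH (5 equiv), AIBN (0.4 equiv), PhMe, 110 °C
Reagents that add atoms: none
Why: Radical denitration (tin hydride chain) fragments the C–N bond after stannyl radical addition to the nitro oxygen and reduces the secondary radical, which removes the only centre (C5) that was a mixture.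

Step 18
Reactants: 32 the decalone from step 17
Product: 34 tert-butyl N-[(1R,4R,4aR,8aS)-4-[(2S,5R)-5-{2-[(tert-butoxycarbonyl)amino]propan-2-yl}-2-methyloxolan-2-yl]-1,6-dimethyl-5-{[(trifluoromethyl)sulfonyl]oxy}-1,2,3,4,4a,7,8,8a-octahydronaphthalen-1-yl]carbamate, via tripotassium enolate 33 (not isolated)
Conditions: KN(SiMe3)2 (3.3 equiv), THF, −78 °C; then PhNTf2, −78 to 0 °C; NH4Cl
Reagents that add atoms: N-phenylbis(trifluoromethanesulfonimide), O=S(=O)(N(c1ccccc1)S(=O)(=O)C(F)(F)F)C(F)(F)F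
Why: Kinetic enolate trapping, in which the axial C1–H is removed in preference to the C3–H lying near the carbonyl plane of ring A in the cis-decalone, and O-triflation fixes the C1=C2 double bond.

Step 19
Reactants: 34 the enol triflate from step 18
Product: 35 tert-butyl N-[(1R,4R,4aR,8aS)-4-[(2S,5R)-5-{2-[(tert-butoxycarbonyl)amino]propan-2-yl}-2-methyloxolan-2-yl]-1,6-dimethyl-1,2,3,4,4a,7,8,8a-octahydronaphthalen-1-yl]carbamate
Conditions: Pd(OAc)2 (5 mol%), PPh3 (10 mol%), HCO2H, Bu3N, DMF, 60 °C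
Reagents that add atoms: none
Why: Palladium-catalysed formate reduction of the enol triflate (oxidative addition, hydride transfer, reductive elimination) replaces OTf by H without moving the double bond or touching C3.

Step 20
Reactants: 35 the bis-Boc alkene from step 19
Product: 38 N-[(1R,4R,4aR,8aS)-4-[(2S,5R)-5-(2-formamidopropan-2-yl)-2-methyloxolan-2-yl]-1,6-dimethyl-1,2,3,4,4a,7,8,8a-octahydronaphthalen-1-yl]formamide, via silyl carbamate 36 (not isolated), via diamine 37 (not isolated)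
Conditions: Me3SiOTf, 2,6-lutidine, CH2Cl2, 0 °C; MeOH; then AcOCHO, Et3N, CH2Cl2, 0 °C to rt
Reagents that add atoms: acetic formic anhydride, CC(=O)OC=O
Why: Silyl triflate-mediated Boc cleavage avoids strong protic acid, so the trisubstituted alkene survives, and N-formylation of the two hindered amines with the mixed anhydride gives the target.

## Compound list

1 | (S)-(+)-linalool, (3S)-3,7-dimethylocta-1,6-dien-3-ol | C=C[C@@](C)(O)CCC=C(C)C | starting material
2 | (3S)-5-[(2S)-3,3-dimethyloxiran-2-yl]-3-methylpent-1-en-3-ol | C=C[C@@](C)(O)CC[C@@H]1OC1(C)C | intermediate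
3 | 2-[(2R,5S)-5-ethenyl-5-methyloxolan-2-yl]propan-2-ol (cis-furanoid linalool oxide) | C=C[C@]1(C)CC[C@H](C(C)(C)O)O1 | intermediate
4 | chlorosulfite of 3 (not isolated) | C=C[C@]1(C)CC[C@H](C(C)(C)OS(=O)Cl)O1 | intermediate
5 | (2S,5R)-2-ethenyl-2-methyl-5-(prop-1-en-2-yl)oxolane | C=C[C@]1(C)CC[C@H](C(C)=C)O1 | intermediate
6 | (2S,5R)-5-(2-azidopropan-2-yl)-2-ethenyl-2-methyloxolane | C=C[C@]1(C)CC[C@H](C(C)(C)N=[N+]=[N-])O1 | intermediate
7 | trimethyliminophosphorane of 8 (not isolated) | C=C[C@]1(C)CC[C@H](C(C)(C)N=P(C)(C)C)O1 | intermediate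
8 | 2-[(2R,5S)-5-ethenyl-5-methyloxolan-2-yl]propan-2-amine | C=C[C@]1(C)CC[C@H](C(C)(C)N)O1 | intermediate
9 | tert-butyl N-{2-[(2R,5S)-5-ethenyl-5-methyloxolan-2-yl]propan-2-yl}carbamate | C=C[C@]1(C)CC[C@H](C(C)(C)NC(=O)OC(C)(C)C)O1 | intermediate
10 | ozonide (1,2,4-trioxolan-3-yl in place of ethenyl) of 9 (not isolated) | C1OOC(O1)[C@]2(C)CC[C@H](C(C)(C)NC(=O)OC(C)(C)C)O2 | intermediate
11 | tert-butyl N-{2-[(2R,5S)-5-formyl-5-methyloxolan-2-yl]propan-2-yl}carbamate (fragment A) | O=C[C@]1(C)CC[C@H](C(C)(C)NC(=O)OC(C)(C)C)O1 | intermediate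
12 | (S)-(+)-carvone, (5S)-2-methyl-5-(prop-1-en-2-yl)cyclohex-2-en-1-one | CC1=CC[C@@H](CC1=O)C(C)=C | starting material
13 | (2S,5S)-2-methyl-5-(prop-1-en-2-yl)cyclohexan-1-one (trans-dihydrocarvone, not isolated) | C[C@H]1CC[C@@H](CC1=O)C(C)=C | intermediate
14 | (1S,2S,5S)-2-methyl-5-(prop-1-en-2-yl)cyclohexan-1-ol (all-equatorial dihydrocarveol) | C[C@H]1CC[C@@H](C[C@@H]1O)C(C)=C | intermediate
15 | O,C-bis(9-borabicyclo[3.3.1]nonan-9-yl) adduct of 14 (side-chain CH epimers, not isolated) | C[C@H]1CC[C@@H](C[C@@H]1OB2C3CCCC2CCC3)C(C)CB4C5CCCC4CCC5 | intermediate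
16 | (1S,2S,5S)-5-(1-hydroxypropan-2-yl)-2-methylcyclohexan-1-ol (side-chain CH epimers) | C[C@H]1CC[C@@H](C[C@@H]1O)C(C)CO | intermediate
17 | (1S,5S,8S)-4,8-dimethyl-2-oxabicyclo[3.3.1]nonan-3-ol (lactol, not isolated) | C[C@H]1CC[C@H]2C[C@@H]1OC(O)C2C | intermediate
18 | (1S,5S,8S)-4,8-dimethyl-2-oxabicyclo[3.3.1]nonan-3-one (C4 epimers) | C[C@H]1CC[C@H]2C[C@@H]1OC(=O)C2C | intermediate
19 | lithium enolate of 18 (not isolated) | C[C@H]1CC[C@H]2C[C@@H]1OC(O[Li])=C2C | intermediate
20 | (1S,4R,5S,8S)-4,8-dimethyl-4-(2-nitroethyl)-2-oxabicyclo[3.3.1]nonan-3-one | C[C@H]1CC[C@H]2C[C@@H]1OC(=O)[C@]2(C)CC[N+](=O)[O-] | intermediate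
21 | (2R)-2-[(1S,3S,4S)-3-hydroxy-4-methylcyclohexyl]-2-methyl-4-nitrobutanoic acid | C[C@H]1CC[C@@H](C[C@@H]1O)[C@@](C)(CC[N+](=O)[O-])C(=O)O | intermediate
22 | (2R)-2-methyl-2-[(1S,4S)-4-methyl-3-oxocyclohexyl]-4-nitrobutanoic acid | C[C@H]1CC[C@@H](CC1=O)[C@@](C)(CC[N+](=O)[O-])C(=O)O | intermediate
23 | mixed tert-butyl carbonic anhydride of 22 (not isolated) | C[C@H]1CC[C@@H](CC1=O)[C@@](C)(CC[N+](=O)[O-])C(=O)OC(=O)OC(C)(C)C | intermediate
24 | acyl azide of 22 (not isolated) | C[C@H]1CC[C@@H](CC1=O)[C@@](C)(CC[N+](=O)[O-])C(=O)N=[N+]=[N-] | intermediate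
25 | (2S,5S)-5-[(2R)-2-isocyanato-4-nitrobutan-2-yl]-2-methylcyclohexan-1-one (not isolated) | C[C@H]1CC[C@@H](CC1=O)[C@@](C)(CC[N+](=O)[O-])N=C=O | intermediate
26 | tert-butyl N-{(2R)-2-[(1S,4S)-4-methyl-3-oxocyclohexyl]-4-nitrobutan-2-yl}carbamate (fragment B) | C[C@H]1CC[C@@H](CC1=O)[C@@](C)(CC[N+](=O)[O-])NC(=O)OC(C)(C)C | intermediate
27 | nitro alcohol from 11 and 26 (C4–OH, C5–NO2, both as epimer mixtures, not isolated) | C[C@H]1CC[C@@H](CC1=O)[C@@](C)(CC(C(O)[C@]2(C)CC[C@H](C(C)(C)NC(=O)OC(C)(C)C)O2)[N+](=O)[O-])NC(=O)OC(C)(C)C | intermediate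
28 | methanesulfonate of 27 (not isolated) | C[C@H]1CC[C@@H](CC1=O)[C@@](C)(CC(C(OS(C)(=O)=O)[C@]2(C)CC[C@H](C(C)(C)NC(=O)OC(C)(C)C)O2)[N+](=O)[O-])NC(=O)OC(C)(C)C | intermediate
29 | tert-butyl N-[(2R,4E)-5-[(2S,5R)-5-{2-[(tert-butoxycarbonyl)amino]propan-2-yl}-2-methyloxolan-2-yl]-2-[(1S,4S)-4-methyl-3-oxocyclohexyl]-4-nitropent-4-en-2-yl]carbamate | C[C@H]1CC[C@@H](CC1=O)[C@@](C)(C/C(=C\[C@]2(C)CC[C@H](C(C)(C)NC(=O)OC(C)(C)C)O2)[N+](=O)[O-])NC(=O)OC(C)(C)C | intermediate
30 | pyrrolidine enamine of 29 (C2=C3, not isolated) | C[C@H]1CC[C@@H](C=C1N3CCCC3)[C@@](C)(C/C(=C\[C@]2(C)CC[C@H](C(C)(C)NC(=O)OC(C)(C)C)O2)[N+](=O)[O-])NC(=O)OC(C)(C)C | intermediate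
31 | cis-fused nitro decalone: 32 carrying a nitro group at C5 (naphthalene C3, both epimers) | C[C@@H]1C(=O)[C@H]2[C@H]([C@]3(C)CC[C@H](C(C)(C)NC(=O)OC(C)(C)C)O3)C([N+](=O)[O-])C[C@@](C)(NC(=O)OC(C)(C)C)[C@H]2CC1 | intermediate
32 | tert-butyl N-[(1R,4R,4aR,6S,8aS)-4-[(2S,5R)-5-{2-[(tert-butoxycarbonyl)amino]propan-2-yl}-2-methyloxolan-2-yl]-1,6-dimethyl-5-oxodecahydronaphthalen-1-yl]carbamate | C[C@@H]1C(=O)[C@H]2[C@H]([C@]3(C)CC[C@H](C(C)(C)NC(=O)OC(C)(C)C)O3)CC[C@@](C)(NC(=O)OC(C)(C)C)[C@H]2CC1 | intermediate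
33 | tripotassium salt of 32 (C1=C2 enolate and both carbamate nitrogens, not isolated) | CC1=C(O[K])[C@H]2[C@H]([C@]3(C)CC[C@H](C(C)(C)N([K])C(=O)OC(C)(C)C)O3)CC[C@@](C)(N([K])C(=O)OC(C)(C)C)[C@H]2CC1 | intermediate
34 | enol triflate: 35 carrying OSO2CF3 at C2 (naphthalene C5) | CC1=C(OS(=O)(=O)C(F)(F)F)[C@H]2[C@H]([C@]3(C)CC[C@H](C(C)(C)NC(=O)OC(C)(C)C)O3)CC[C@@](C)(NC(=O)OC(C)(C)C)[C@H]2CC1 | intermediate
35 | tert-butyl N-[(1R,4R,4aR,8aS)-4-[(2S,5R)-5-{2-[(tert-butoxycarbonyl)amino]propan-2-yl}-2-methyloxolan-2-yl]-1,6-dimethyl-1,2,3,4,4a,7,8,8a-octahydronaphthalen-1-yl]carbamate | CC1=C[C@H]2[C@H]([C@]3(C)CC[C@H](C(C)(C)NC(=O)OC(C)(C)C)O3)CC[C@@](C)(NC(=O)OC(C)(C)C)[C@H]2CC1 | intermediate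
36 | bis(trimethylsilyl carbamate) from 35 (not isolated) | CC1=C[C@H]2[C@H]([C@]3(C)CC[C@H](C(C)(C)NC(=O)O[Si](C)(C)C)O3)CC[C@@](C)(NC(=O)O[Si](C)(C)C)[C@H]2CC1 | intermediate
37 | (1R,4R,4aR,8aS)-4-[(2S,5R)-5-(2-aminopropan-2-yl)-2-methyloxolan-2-yl]-1,6-dimethyl-1,2,3,4,4a,7,8,8a-octahydronaphthalen-1-amine (not isolated) | CC1=C[C@H]2[C@H]([C@]3(C)CC[C@H](C(C)(C)N)O3)CC[C@@](C)(N)[C@H]2CC1 | intermediate
38 | N-[(1R,4R,4aR,8aS)-4-[(2S,5R)-5-(2-formamidopropan-2-yl)-2-methyloxolan-2-yl]-1,6-dimethyl-1,2,3,4,4a,7,8,8a-octahydronaphthalen-1-yl]formamide (CNP0173819.1) | CC1=C[C@H]2[C@H]([C@]3(C)CC[C@H](C(C)(C)NC=O)O3)CC[C@@](C)(NC=O)[C@H]2CC1 | target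

## Step count and risks

Total step count: 20.
Longest linear sequence: 13 steps (steps 1–7 or steps 8–14, then steps 15–20).

Steps most likely to fail:

Step 16 (ring B closure). The β-carbon of the nitroalkene is neopentyl-like and the C4 configuration rests on a conformational argument. Fallback: set out again from nitro ketone 26 and aldehyde 11, in place of steps 15 and 16. A pyrrolidine/acetic acid-mediated crossed aldol condensation joins C3 of the ketone to the non-enolisable aldehyde and gives the (E)-alkylidene ketone F1, in which allylic strain turns the C7 arm axial. Catalytic DBU then forms the C5 nitronate, which adds to C4 of the enone; donor and acceptor roles are exchanged and the oxolane again ends up syn to H8. Protonation at C3 leads back to 31.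

Step 17 (removal of a secondary nitro group with tin hydride, which is much slower than for tertiary nitro groups). Fallback: from 31 the nitro group is carried on instead of being removed. Steps 18 and 19, run with one more equivalent of KN(SiMe3)2 so that the nitro group is held as its nitronate, give the nitro enol triflate F2 and then the nitro alkene F3. With the ketone gone, Zn/AcOH reduces the nitro group to the primary amine F4 without ring closure to an imine. Hydrodeamination with an anomeric amide reagent, N-(benzyloxy)-N-(pivaloyloxy)-4-(trifluoromethyl)benzamide, in MeCN at 45 °C replaces NH2 by H and returns the route to 35.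

Step 4 (hydroazidation must discriminate between two alkenes). Fallback: from alcohol 3, skipping steps 3 to 5. A Ritter reaction with chloroacetonitrile (H2SO4, AcOH, 0 °C to rt) captures the tertiary cation as the chloroacetamide F5, and thiourea in EtOH/AcOH at reflux removes the chloroacetyl group to give amine 8, where the route is rejoined.

Further compounds

F1 | step 16 | tert-butyl N-{(2R)-2-[(1S,4S)-2-{(E)-[(2S,5R)-5-{2-[(tert-butoxycarbonyl)amino]propan-2-yl}-2-methyloxolan-2-yl]methylidene}-4-methyl-3-oxocyclohexyl]-4-nitrobutan-2-yl}carbamate | C[C@H]1CC[C@@H](/C(=C\[C@]2(C)CC[C@H](C(C)(C)NC(=O)OC(C)(C)C)O2)C1=O)[C@@](C)(CC[N+](=O)[O-])NC(=O)OC(C)(C)C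
F2 | step 17 | nitro enol triflate (34 carrying a nitro group at C5, both epimers) | CC1=C(OS(=O)(=O)C(F)(F)F)[C@H]2[C@H]([C@]3(C)CC[C@H](C(C)(C)NC(=O)OC(C)(C)C)O3)C([N+](=O)[O-])C[C@@](C)(NC(=O)OC(C)(C)C)[C@H]2CC1
F3 | step 17 | nitro alkene (35 carrying a nitro group at C5, both epimers) | CC1=C[C@H]2[C@H]([C@]3(C)CC[C@H](C(C)(C)NC(=O)OC(C)(C)C)O3)C([N+](=O)[O-])C[C@@](C)(NC(=O)OC(C)(C)C)[C@H]2CC1
F4 | step 17 | primary amine (35 carrying NH2 at C5, both epimers) | CC1=C[C@H]2[C@H]([C@]3(C)CC[C@H](C(C)(C)NC(=O)OC(C)(C)C)O3)C(N)C[C@@](C)(NC(=O)OC(C)(C)C)[C@H]2CC1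
F5 | step 4 | 2-chloro-N-{2-[(2R,5S)-5-ethenyl-5-methyloxolan-2-yl]propan-2-yl}acetamide | C=C[C@]1(C)CC[C@H](C(C)(C)NC(=O)CCl)O1
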